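**Plan**

- Numbering used: C1 carboxyl carbon, C2 the CHMe carbon, C3 and C6 the two carbons of the 1,2-dioxane, C7 and C8 the chain, C9 the carbinol carbon, C10 the methylidene-bearing carbon.
- Cuts, in retrosynthetic order: C9–C10 (2-lithioalkene from dihydro-β-ionone plus a C9 aldehyde), then O–C6 of the dioxane, then O–C3 (SN2 by hydrogen peroxide), then C2–C3 (anti-crotylboration, the vinyl group being the latent C1 carboxyl).
- Enabling feature: C6 is fully substituted and stands 1,4 to the C9 oxygen (C6–C7–C8–C9). A temporary cyclopropane C6–C7–C8, whose C6–C8 bond is absent from the target, with C9 as an acetal (latent oxocarbenium ion), makes C6 a configurationally defined tertiary electrophile.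
- Forward: geraniol (C3–C6, 6-Me, C8, C9) + CH2 (C7) → cyclopropyl acetal → C3 aldehyde → crotylation (C1, C2, 2-Me) → C3 hydroperoxide → acid-catalysed dioxane closure with cyclopropane opening → C1 ester and C9 aldehyde → side chain.
- Stereochemistry: C6 from the asymmetric cyclopropanation, transferred with inversion in the ring closure; C2 and C3 from the crotylboration, C3 then inverted by peroxide; C9 from a reagent-controlled ketone reduction.

Key step: step 8

Assumption: the (4S,5S)-dioxaborolane ligand is taken to deliver the methylene to geraniol with the same facial sense as it does to other (E)-allylic alcohols, which gives the (1R,2R)-cyclopropane; if the sense were opposite, the (4R,5R)-ligand would be used.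

**Route**

Step 1
Reactants: 1 geraniol
Product: 2 [(1R,2R)-2-methyl-2-(4-methylpent-3-en-1-yl)cyclopropyl]methanol
Conditions: Zn(CH2I)2·DME (from Et2Zn + CH2I2), (4S,5S)-2-butyl-N,N,N′,N′-tetramethyl-1,3,2-dioxaborolane-4,5-dicarboxamide (1.2 equiv), CH2Cl2, −10 °C → rt; aq. NH4Cl
Reagents that add atoms: diiodomethane, ICI
Why: Hydroxyl-directed Simmons–Smith reaction in its Charette asymmetric form, in which the zinc alkoxide bound to the chiral dioxaborolane should deliver CH2 (the future C7) to one face of the allylic double bond only, setting C6 and the helper centre C8 trans to each other from the E alkene while the remote trisubstituted alkene stays untouched.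

Step 2
Reactants: 2 [(1R,2R)-2-methyl-2-(4-methylpent-3-en-1-yl)cyclopropyl]methanol
Product: 3 (1R,2R)-2-methyl-2-(4-methylpent-3-en-1-yl)cyclopropane-1-carbaldehyde
Conditions: TEMPO (cat.), PhI(OAc)2, CH2Cl2, rt
Reagents that add atoms: none
Why: Oxoammonium-mediated (TEMPO) oxidation of a primary alcohol should stop at the aldehyde and leave the alkene and the cyclopropane alone.

Step 3
Reactants: 3 (1R,2R)-2-methyl-2-(4-methylpent-3-en-1-yl)cyclopropane-1-carbaldehyde
Product: 4 (1R,2R)-1-(dimethoxymethyl)-2-methyl-2-(4-methylpent-3-en-1-yl)cyclopropane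
Conditions: HC(OMe)3, PPTS (cat.), CH2Cl2, rt
Reagents that add atoms: trimethyl orthoformate, COC(OC)OC
Why: Mild acid-catalysed acetalisation should give the dimethyl acetal, which shields C9 from the basic peroxide of step 7 and stores the oxocarbenium ion needed in step 8.

Step 4
Reactants: 4 (1R,2R)-1-(dimethoxymethyl)-2-methyl-2-(4-methylpent-3-en-1-yl)cyclopropane
Product: 5 3-[(1R,2R)-2-(dimethoxymethyl)-1-methylcyclopropyl]propanal
Conditions: O3, CH2Cl2, −78 °C (Sudan Red 7B end point); Me2S, −78 °C → rt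
Reagents that add atoms: ozone, [O-][O+]=O
Why: Ozonolysis with reductive work-up should cleave the only alkene to the C3 aldehyde, the indicator preventing over-oxidation of the acetal.

Step 5
Reactants: 5 3-[(1R,2R)-2-(dimethoxymethyl)-1-methylcyclopropyl]propanal
Product: 6 (3R,4S)-1-[(1R,2R)-2-(dimethoxymethyl)-1-methylcyclopropyl]-4-methylhex-5-en-3-ol
Conditions: diisopropyl (4R,5R)-2-[(2E)-but-2-en-1-yl]-1,3,2-dioxaborolane-4,5-dicarboxylate (1.5 equiv), 4 Å molecular sieves, toluene, −78 °C; aq. NaOH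
Reagents that add atoms: diisopropyl (4R,5R)-2-[(2E)-but-2-en-1-yl]-1,3,2-dioxaborolane-4,5-dicarboxylate, CC(C)OC(=O)[C@@H]1OB(C/C=C/C)O[C@H]1C(=O)OC(C)C
Why: Roush crotylboration through a chair six-membered transition state, in which the E reagent should give the anti relationship and the (R,R)-tartrate should direct attack to the Si face of the aldehyde, sets C2 and C3 (anti, as needed for the inversion in step 7); minor diastereomers from imperfect reagent control should be removable at this alcohol stage.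

Step 6
Reactants: 6 (3R,4S)-1-[(1R,2R)-2-(dimethoxymethyl)-1-methylcyclopropyl]-4-methylhex-5-en-3-ol
Product: 7 (3R,4S)-1-[(1R,2R)-2-(dimethoxymethyl)-1-methylcyclopropyl]-4-methylhex-5-en-3-yl methanesulfonate
Conditions: MsCl, Et3N, CH2Cl2, 0 °C
Reagents that add atoms: methanesulfonyl chloride, CS(=O)(=O)Cl
Why: Standard sulfonylation of a secondary alcohol with retention at C3 should give the leaving group without touching the acetal.

Step 7
Reactants: 7 (3R,4S)-1-[(1R,2R)-2-(dimethoxymethyl)-1-methylcyclopropyl]-4-methylhex-5-en-3-yl methanesulfonate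
Product: 8 (1R,2R)-1-(dimethoxymethyl)-2-[(3S,4S)-3-hydroperoxy-4-methylhex-5-en-1-yl]-2-methylcyclopropane
Conditions: H2O2 (50% aq., excess), KOH, MeOH, 0 °C → rt
Reagents that add atoms: hydrogen peroxide, OO
Why: SN2 perhydrolysis of a secondary sulfonate by the hydroperoxide anion should proceed with inversion at C3 and so convert the 2,3-anti alcohol derivative into the 2,3-syn hydroperoxide, acetal and cyclopropane being inert to base.

Step 8
Reactants: 8 (1R,2R)-1-(dimethoxymethyl)-2-[(3S,4S)-3-hydroperoxy-4-methylhex-5-en-1-yl]-2-methylcyclopropane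
Product: 11 (3S,6S)-3-[(2S)-but-3-en-2-yl]-6-(3,3-dimethoxypropyl)-6-methyl-1,2-dioxane, via cyclopropylcarbinyl oxocarbenium triflate 9 (not isolated), via methyl enol ether 10 (not isolated)
Conditions: Me3SiOTf (0.2 equiv), CH2Cl2 (0.01 M), −78 → −30 °C; Et3N
Reagents that add atoms: none
Why: Proposed new method: Me3SiOTf should ionise the dimethyl acetal to the cyclopropylcarbinyl oxocarbenium ion 9, whose charge is shared with C6, the only fully substituted ring carbon, so that the distal oxygen of the C3 hydroperoxide attacks C6 from the side opposite to the breaking C6–C8 bond, C8=C9 forms as the methyl enol ether 10, and the released acid and methanol return 10 to the dimethyl acetal 11 (a net isomerisation, catalytic in acid). The closest known reaction types are the stereoinvertive substitution at the quaternary carbon of cyclopropylcarbinyl cations to give tertiary homoallyl products, the acid-promoted opening of acylcyclopropanes by internal nucleophiles with inversion, and the Lewis-acid-mediated closure of hydroperoxides onto tertiary oxetanes and epoxides. The 1,2-dioxane closes in the 6-exo-tet mode through a chair with the C3 side chain equatorial. The new stereocentre C6 is fixed by the configuration of the cyclopropane carbon through inversion and not by the weak axial/equatorial preference of methyl against chain, while C8 ceases to be stereogenic. The step needs attack at C6 and not at C7 or C9, and by the peroxide oxygen and not by the vinyl group; the tertiary nature of C6, the six-membered ring size, the reversibility of peroxyacetal formation at C9, the low nucleophilicity of a monosubstituted alkene and high dilution should secure this.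

Step 9
Reactants: 11 (3S,6S)-3-[(2S)-but-3-en-2-yl]-6-(3,3-dimethoxypropyl)-6-methyl-1,2-dioxane
Product: 13 (2R)-2-[(3S,6S)-6-(3,3-dimethoxypropyl)-6-methyl-1,2-dioxan-3-yl]propanoic acid, via aldehyde 12 (not isolated)
Conditions: O3, MeCN/H2O (9:1), 0 °C; then NaClO2, NaH2PO4, 0 °C → rt
Reagents that add atoms: ozone, [O-][O+]=O; water, O; sodium chlorite, [Na+].[O-]Cl=O
Why: Ozonolysis in aqueous acetonitrile should cleave the only C=C bond to aldehyde 12 by hydration of the carbonyl oxide, and chlorite (Pinnick-type oxidation, the hydrogen peroxide formed serving as hypochlorite scavenger) should oxidise it at once, so that the epimerisable, base-labile β-peroxy aldehyde is never handled and C2 keeps its configuration.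

Step 10
Reactants: 13 (2R)-2-[(3S,6S)-6-(3,3-dimethoxypropyl)-6-methyl-1,2-dioxan-3-yl]propanoic acid
Product: 14 methyl (2R)-2-[(3S,6S)-6-(3,3-dimethoxypropyl)-6-methyl-1,2-dioxan-3-yl]propanoate
Conditions: Me3SiCHN2, MeOH/toluene, 0 °C
Reagents that add atoms: (trimethylsilyl)diazomethane, C[Si](C)(C)C=[N+]=[N-]
Why: Esterification by the diazoalkane under neutral conditions should protect the acid for steps 13 to 15 without risk to the acetal, the peroxide or C2.

Step 11
Reactants: 14 methyl (2R)-2-[(3S,6S)-6-(3,3-dimethoxypropyl)-6-methyl-1,2-dioxan-3-yl]propanoate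
Product: 15 methyl (2R)-2-[(3S,6S)-6-methyl-6-(3-oxopropyl)-1,2-dioxan-3-yl]propanoate
Conditions: PPTS (cat.), acetone/H2O (9:1), 50 °C
Reagents that add atoms: water, O
Why: Mild acid hydrolysis of the dimethyl acetal should release the C9 aldehyde, dialkyl peroxides and methyl esters being stable to dilute acid.

Step 12
Reactants: 16 dihydro-β-ionone
Product: 17 N′-[4-(2,6,6-trimethylcyclohex-1-en-1-yl)butan-2-ylidene]-2,4,6-tri(propan-2-yl)benzenesulfonohydrazide
Conditions: 2,4,6-triisopropylbenzenesulfonyl hydrazide, HCl (cat.), MeOH, rt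
Reagents that add atoms: 2,4,6-triisopropylbenzenesulfonyl hydrazide, CC(C)c1cc(C(C)C)c(S(=O)(=O)NN)c(C(C)C)c1
Why: Acid-catalysed condensation of a methyl ketone with the arylsulfonyl hydrazide should give the hydrazone needed for the Shapiro reaction.

Step 13
Reactants: 17 N′-[4-(2,6,6-trimethylcyclohex-1-en-1-yl)butan-2-ylidene]-2,4,6-tri(propan-2-yl)benzenesulfonohydrazide; 15 methyl (2R)-2-[(3S,6S)-6-methyl-6-(3-oxopropyl)-1,2-dioxan-3-yl]propanoate
Product: 19 methyl (2R)-2-[(3S,6R)-6-[(3RS)-3-hydroxy-4-methylidene-6-(2,6,6-trimethylcyclohex-1-en-1-yl)hexyl]-6-methyl-1,2-dioxan-3-yl]propanoate, via vinyllithium 18 (not isolated)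
Conditions: 17, n-BuLi (2.1 equiv), THF, −78 → 0 °C; then −78 °C, 15 (0.8 equiv); aq. quench
Reagents that add atoms: none
Why: Shapiro reaction, in which the hydrazone dianion (deprotonated at the methyl group) should lose sulfinate and nitrogen to give the 2-lithio-1-alkene 18, and this should add to the aldehyde at −78 °C much faster than to the hindered ester or the dialkyl peroxide; C9 forms as a mixture that steps 14 and 15 correct.

Step 14
Reactants: 19 methyl (2R)-2-[(3S,6R)-6-[(3RS)-3-hydroxy-4-methylidene-6-(2,6,6-trimethylcyclohex-1-en-1-yl)hexyl]-6-methyl-1,2-dioxan-3-yl]propanoate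
Product: 20 methyl (2R)-2-[(3S,6S)-6-methyl-6-[4-methylidene-3-oxo-6-(2,6,6-trimethylcyclohex-1-en-1-yl)hexyl]-1,2-dioxan-3-yl]propanoate
Conditions: Dess–Martin periodinane, CH2Cl2, 0 °C → rt
Reagents that add atoms: none
Why: Dess–Martin oxidation of the allylic alcohol should give the α-methylene ketone under neutral conditions that spare the peroxide and both alkenes.

Step 15
Reactants: 20 methyl (2R)-2-[(3S,6S)-6-methyl-6-[4-methylidene-3-oxo-6-(2,6,6-trimethylcyclohex-1-en-1-yl)hexyl]-1,2-dioxan-3-yl]propanoate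
Product: 21 methyl (2R)-2-[(3S,6R)-6-[(3R)-3-hydroxy-4-methylidene-6-(2,6,6-trimethylcyclohex-1-en-1-yl)hexyl]-6-methyl-1,2-dioxan-3-yl]propanoate
Conditions: (S)-2-methyl-CBS-oxazaborolidine (0.5 equiv), catecholborane, toluene, −78 °C; MeOH, aq. NaHCO3
Reagents that add atoms: none
Why: Corey–Bakshi–Shibata reduction, in which the 1-substituted vinyl group acts as the large and the CH2 chain as the small substituent, so that the (S)-catalyst should deliver hydride in the 1,2 sense to give the 9R alcohol, the remote stereocentres having no say.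

Step 16
Reactants: 21 methyl (2R)-2-[(3S,6R)-6-[(3R)-3-hydroxy-4-methylidene-6-(2,6,6-trimethylcyclohex-1-en-1-yl)hexyl]-6-methyl-1,2-dioxan-3-yl]propanoate
Product: 22 (2R)-2-[(3S,6R)-6-[(3R)-3-hydroxy-4-methylidene-6-(2,6,6-trimethylcyclohex-1-en-1-yl)hexyl]-6-methyl-1,2-dioxan-3-yl]propanoic acid
Conditions: LiOH, THF/MeOH/H2O, 0 °C → rt; 1 M HCl to pH 3
Reagents that add atoms: lithium hydroxide, [Li+].[OH-]
Why: Saponification of the methyl ester at low temperature should free the acid without retro-oxa-Michael opening of the β-peroxy ester or epimerisation at C2, as is usual for dioxane propanoates of this kind.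

**Compound list**

1 | geraniol, (2E)-3,7-dimethylocta-2,6-dien-1-ol | CC(C)=CCC/C(C)=C/CO | starting material
2 | [(1R,2R)-2-methyl-2-(4-methylpent-3-en-1-yl)cyclopropyl]methanol | CC(C)=CCC[C@]1(C)C[C@H]1CO | intermediate
3 | (1R,2R)-2-methyl-2-(4-methylpent-3-en-1-yl)cyclopropane-1-carbaldehyde | CC(C)=CCC[C@]1(C)C[C@H]1C=O | intermediate
4 | (1R,2R)-1-(dimethoxymethyl)-2-methyl-2-(4-methylpent-3-en-1-yl)cyclopropane | CC(C)=CCC[C@]1(C)C[C@H]1C(OC)OC | intermediate
5 | 3-[(1R,2R)-2-(dimethoxymethyl)-1-methylcyclopropyl]propanal | O=CCC[C@]1(C)C[C@H]1C(OC)OC | intermediate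
6 | (3R,4S)-1-[(1R,2R)-2-(dimethoxymethyl)-1-methylcyclopropyl]-4-methylhex-5-en-3-ol | C=C[C@H](C)[C@H](O)CC[C@]1(C)C[C@H]1C(OC)OC | intermediate
7 | (3R,4S)-1-[(1R,2R)-2-(dimethoxymethyl)-1-methylcyclopropyl]-4-methylhex-5-en-3-yl methanesulfonate | C=C[C@H](C)[C@H](OS(C)(=O)=O)CC[C@]1(C)C[C@H]1C(OC)OC | intermediate
8 | (1R,2R)-1-(dimethoxymethyl)-2-[(3S,4S)-3-hydroperoxy-4-methylhex-5-en-1-yl]-2-methylcyclopropane | C=C[C@H](C)[C@@H](OO)CC[C@]1(C)C[C@H]1C(OC)OC | intermediate
9 | methyl{[(1R,2R)-2-[(3S,4S)-3-hydroperoxy-4-methylhex-5-en-1-yl]-2-methylcyclopropyl]methylidene}oxonium trifluoromethanesulfonate | C=C[C@H](C)[C@@H](OO)CC[C@]1(C)C[C@H]1C=[O+]C.[O-]S(=O)(=O)C(F)(F)F | intermediate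
10 | (3S,6S)-3-[(2S)-but-3-en-2-yl]-6-(3-methoxyprop-2-en-1-yl)-6-methyl-1,2-dioxane (E/Z mixture) | COC=CC[C@]1(C)CC[C@@H]([C@@H](C)C=C)OO1 | intermediate
11 | (3S,6S)-3-[(2S)-but-3-en-2-yl]-6-(3,3-dimethoxypropyl)-6-methyl-1,2-dioxane | COC(OC)CC[C@]1(C)CC[C@@H]([C@@H](C)C=C)OO1 | intermediate
12 | (2R)-2-[(3S,6S)-6-(3,3-dimethoxypropyl)-6-methyl-1,2-dioxan-3-yl]propanal | COC(OC)CC[C@]1(C)CC[C@@H]([C@@H](C)C=O)OO1 | intermediate
13 | (2R)-2-[(3S,6S)-6-(3,3-dimethoxypropyl)-6-methyl-1,2-dioxan-3-yl]propanoic acid | COC(OC)CC[C@]1(C)CC[C@@H]([C@@H](C)C(=O)O)OO1 | intermediate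
14 | methyl (2R)-2-[(3S,6S)-6-(3,3-dimethoxypropyl)-6-methyl-1,2-dioxan-3-yl]propanoate | COC(OC)CC[C@]1(C)CC[C@@H]([C@@H](C)C(=O)OC)OO1 | intermediate
15 | methyl (2R)-2-[(3S,6S)-6-methyl-6-(3-oxopropyl)-1,2-dioxan-3-yl]propanoate | O=CCC[C@]1(C)CC[C@@H]([C@@H](C)C(=O)OC)OO1 | intermediate
16 | dihydro-β-ionone, 4-(2,6,6-trimethylcyclohex-1-en-1-yl)butan-2-one | CC(=O)CCC1=C(C)CCCC1(C)C | starting material
17 | N′-[4-(2,6,6-trimethylcyclohex-1-en-1-yl)butan-2-ylidene]-2,4,6-tri(propan-2-yl)benzenesulfonohydrazide | CC(CCC1=C(C)CCCC1(C)C)=NNS(=O)(=O)c1c(C(C)C)cc(C(C)C)cc1C(C)C | intermediate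
18 | [4-(2,6,6-trimethylcyclohex-1-en-1-yl)but-1-en-2-yl]lithium | [Li]C(=C)CCC1=C(C)CCCC1(C)C | intermediate
19 | methyl (2R)-2-[(3S,6R)-6-[(3RS)-3-hydroxy-4-methylidene-6-(2,6,6-trimethylcyclohex-1-en-1-yl)hexyl]-6-methyl-1,2-dioxan-3-yl]propanoate | C=C(CCC1=C(C)CCCC1(C)C)C(O)CC[C@]1(C)CC[C@@H]([C@@H](C)C(=O)OC)OO1 | intermediate
20 | methyl (2R)-2-[(3S,6S)-6-methyl-6-[4-methylidene-3-oxo-6-(2,6,6-trimethylcyclohex-1-en-1-yl)hexyl]-1,2-dioxan-3-yl]propanoate | C=C(CCC1=C(C)CCCC1(C)C)C(=O)CC[C@]1(C)CC[C@@H]([C@@H](C)C(=O)OC)OO1 | intermediate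
21 | methyl (2R)-2-[(3S,6R)-6-[(3R)-3-hydroxy-4-methylidene-6-(2,6,6-trimethylcyclohex-1-en-1-yl)hexyl]-6-methyl-1,2-dioxan-3-yl]propanoate | C=C(CCC1=C(C)CCCC1(C)C)[C@H](O)CC[C@]1(C)CC[C@@H]([C@@H](C)C(=O)OC)OO1 | intermediate
22 | (2R)-2-[(3S,6R)-6-[(3R)-3-hydroxy-4-methylidene-6-(2,6,6-trimethylcyclohex-1-en-1-yl)hexyl]-6-methyl-1,2-dioxan-3-yl]propanoic acid | C=C(CCC1=C(C)CCCC1(C)C)[C@H](O)CC[C@]1(C)CC[C@@H]([C@@H](C)C(=O)O)OO1 | target

**Step count and risks**

Total: 16 steps. Longest linear sequence: 15 steps (steps 1 to 11 and 13 to 16, from geraniol).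

Steps most likely to fail:

1. Step 8 (Proposed new method). The acetal may ionise without the ring closing: the hydroperoxide or methanol may be captured at the oxocarbenium carbon, or the cyclopropane may open through a free tertiary cation, with elimination and loss of stereochemical fidelity at C6. Fallback, with known chemistry, keeping the same O–C6 closure with inversion but on a tertiary oxetane; it sets out from 1 and comes back at 10 and then 11. Sharpless asymmetric epoxidation of geraniol 1 (Ti(OiPr)4, D-(−)-diethyl tartrate, t-BuOOH) gives the (2R,3R)-epoxy alcohol F1. NaAlH2(OCH2CH2OMe)2 opens it at C2 to the (3R)-1,3-diol F2. n-BuLi and TsCl give the primary tosylate F3, which a second equivalent of n-BuLi closes to the (2R)-oxetane F4. Ozonolysis gives the oxetane aldehyde F5. Crotylboration as in step 5, mesylation as in step 6 and perhydrolysis as in step 7 give the homoallylic alcohol F6, the mesylate F7 and the oxetane hydroperoxide F8. Yb(OTf)3 or Me3SiOTf then opens the oxetane at its tertiary carbon in the 6-exo mode with inversion to the dioxane ethanol F9. Dess–Martin oxidation gives the dioxane acetaldehyde F10, and Wittig reaction with Ph3P=CHOMe gives enol ether 10, which PPTS in methanol converts into 11.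

2. Step 7. Elimination toward the allylic C2–H may outrun the slow substitution at the hindered secondary carbon. Fallback, setting out from 6 and coming back at 8: the alcohol is converted (Tf2O, 2,6-lutidine, −78 °C) into the triflate F11, which alkylates 2-methoxypropan-2-yl hydroperoxide (CsOH·H2O, DMF, 0 °C) with inversion to the peroxyketal F12; PPTS in methanol removes the ketal, keeps the dimethyl acetal and gives 8.

3. Step 13. The organolithium may attack the O–O bond or the ester, or enolise the aldehyde. Fallback, setting out from 15 and 17 and coming back at 20, which also makes step 14 unnecessary: Pinnick oxidation of 15 gives the carboxylic acid F13 and oxalyl chloride the acid chloride F14; vinyllithium 18, made from 17 as in step 13, is quenched with Bu3SnCl to the alkenylstannane F15; Stille acylation of F14 with F15 (PdCl2(PPh3)2, toluene, 60 °C) gives enone 20.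

**Further compounds**

F1 | step 8 | [(2R,3R)-3-methyl-3-(4-methylpent-3-en-1-yl)oxiran-2-yl]methanol | CC(C)=CCC[C@@]1(C)O[C@@H]1CO
F2 | step 8 | (3R)-3,7-dimethyloct-6-ene-1,3-diol | CC(C)=CCC[C@@](C)(O)CCO
F3 | step 8 | (3R)-3-hydroxy-3,7-dimethyloct-6-en-1-yl 4-methylbenzenesulfonate | CC(C)=CCC[C@@](C)(O)CCOS(=O)(=O)c1ccc(C)cc1
F4 | step 8 | (2R)-2-methyl-2-(4-methylpent-3-en-1-yl)oxetane | CC(C)=CCC[C@]1(C)CCO1
F5 | step 8 | 3-[(2R)-2-methyloxetan-2-yl]propanal | O=CCC[C@]1(C)CCO1
F6 | step 8 | (3R,4S)-4-methyl-1-[(2R)-2-methyloxetan-2-yl]hex-5-en-3-ol | C=C[C@H](C)[C@H](O)CC[C@]1(C)CCO1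
F7 | step 8 | (3R,4S)-4-methyl-1-[(2R)-2-methyloxetan-2-yl]hex-5-en-3-yl methanesulfonate | C=C[C@H](C)[C@H](OS(C)(=O)=O)CC[C@]1(C)CCO1
F8 | step 8 | (2R)-2-[(3S,4S)-3-hydroperoxy-4-methylhex-5-en-1-yl]-2-methyloxetane | C=C[C@H](C)[C@@H](OO)CC[C@]1(C)CCO1
F9 | step 8 | 2-[(3S,6S)-6-[(2S)-but-3-en-2-yl]-3-methyl-1,2-dioxan-3-yl]ethan-1-ol | OCC[C@]1(C)CC[C@@H]([C@@H](C)C=C)OO1
F10 | step 8 | 2-[(3S,6S)-6-[(2S)-but-3-en-2-yl]-3-methyl-1,2-dioxan-3-yl]acetaldehyde | O=CC[C@]1(C)CC[C@@H]([C@@H](C)C=C)OO1
F11 | step 7 | (3R,4S)-1-[(1R,2R)-2-(dimethoxymethyl)-1-methylcyclopropyl]-4-methylhex-5-en-3-yl trifluoromethanesulfonate | C=C[C@H](C)[C@H](OS(=O)(=O)C(F)(F)F)CC[C@]1(C)C[C@H]1C(OC)OC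
F12 | step 7 | (1R,2R)-1-(dimethoxymethyl)-2-[(3S,4S)-3-[(2-methoxypropan-2-yl)peroxy]-4-methylhex-5-en-1-yl]-2-methylcyclopropane | C=C[C@H](C)[C@@H](OOC(C)(C)OC)CC[C@]1(C)C[C@H]1C(OC)OC
F13 | step 13 | 3-[(3S,6S)-6-[(2R)-1-methoxy-1-oxopropan-2-yl]-3-methyl-1,2-dioxan-3-yl]propanoic acid | OC(=O)CC[C@]1(C)CC[C@@H]([C@@H](C)C(=O)OC)OO1
F14 | step 13 | methyl (2R)-2-[(3S,6S)-6-(3-chloro-3-oxopropyl)-6-methyl-1,2-dioxan-3-yl]propanoate | ClC(=O)CC[C@]1(C)CC[C@@H]([C@@H](C)C(=O)OC)OO1
F15 | step 13 | tributyl[4-(2,6,6-trimethylcyclohex-1-en-1-yl)but-1-en-2-yl]stannane | CCCC[Sn](CCCC)(CCCC)C(=C)CCC1=C(C)CCCC1(C)C
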